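**Retrosynthetic overview**
1. Oxepane (last ring): break C16–O. The tertiary C3–OH displaces a C16 triflate in a seco-diol; this is the pivotal C–O closure.
2. Oxonane: break C6–C7. An intramolecular B-alkyl Suzuki coupling joins a C3 allyl arm to a C9 2-bromoallyl arm and gives C7=CH2 directly; the same 9-BBN charge sets C15 and delivers C16–OH.
3. C3 carbinol: chelate-controlled allylation of a C3 methyl ketone, which comes from Wacker oxidation of a C2 vinyl group.
4. Tetrahydrofuran and C11–OH: break C2–O–C9, C9–C10 and C11–O in one oxocarbenium → Prins → acyloxonium relay between an allylic octanoate and 3-bromobut-3-enal.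
5. Ring A is (R)-carvone: anti aldol with acrolein (C1–C2), then epoxidation/Wharton/Mitsunobu moves oxygen from C10 to C12. Ring order: cyclohexane (bought) → tetrahydrofuran → oxonane → oxepane.

Assumption: atom labels C1–C20 follow the usual cladiellin/briarellin numbering (C2–O–C9 bridge, C3–O–C16 oxepane, C7=C19H2, C11 carbinol, C12 ester), and the target is (1S,2S,3S,9S,10R,11R,12S,14S,15R) as drawn.

**Step 1**
Reactants: 1 (R)-(−)-carvone; 2 acrolein
Product: 5 (5R,6R)-2-methyl-5-(prop-1-en-2-yl)-6-[(1R)-1-(triethylsilyloxy)prop-2-en-1-yl]cyclohex-2-en-1-one, via lithium dienolate 3 (not isolated), via lithium aldolate 4 (not isolated)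
Conditions: LDA, THF, −78 °C; 2, −78 °C, 15 min; TESOTf, −78 to −40 °C
Reagents that add atoms: triethylsilyl trifluoromethanesulfonate, CC[Si](CC)(CC)OS(=O)(=O)C(F)(F)F
Why: Kinetic α′-enolate aldol addition, in which attack anti to the isopropenyl group sets C1 trans to C14, the Zimmerman–Traxler chair of the ring-locked E-enolate gives the anti C1/C2 pair (about 4:1 expected, syn isomer removed here), and in-situ silylation blocks retro-aldol.

**Step 2**
Reactants: 5
Product: 6 (1R,3R,4R,6R)-1-methyl-4-(prop-1-en-2-yl)-3-[(1R)-1-(triethylsilyloxy)prop-2-en-1-yl]-7-oxabicyclo[4.1.0]heptan-2-one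
Conditions: 30% H2O2, NaOH (0.3 equiv), MeOH, 0 °C
Reagents that add atoms: hydrogen peroxide, OO
Why: Weitz–Scheffer nucleophilic epoxidation touches only the enone, and axial attack of HOO− at C12 anti to the C14 isopropenyl group places the oxirane trans to it, as with carvone itself.

**Step 3**
Reactants: 6
Product: 8 (1R,4R,5R)-2-methyl-5-(prop-1-en-2-yl)-4-[(1R)-1-(triethylsilyloxy)prop-2-en-1-yl]cyclohex-2-en-1-ol, via epoxy hydrazone 7 (not isolated)
Conditions: N2H4·H2O, AcOH (cat.), MeOH, 0 °C to rt, Ar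
Reagents that add atoms: none
Why: Wharton transposition, in which hydrazone formation, epoxide opening and loss of N2 move the alkene to C10=C11 and leave the C12–O bond and its configuration untouched.

**Step 4**
Reactants: 8; 9 octanoic acid
Product: 10 (1S,4R,5R)-2-methyl-5-(prop-1-en-2-yl)-4-[(1R)-1-(triethylsilyloxy)prop-2-en-1-yl]cyclohex-2-en-1-yl octanoate
Conditions: PPh3, DIAD, toluene, 0 °C to rt
Reagents that add atoms: none
Why: Mitsunobu esterification inverts the pseudoaxial allylic C12–OH by SN2 displacement and so installs the natural octanoate as (12S), cis to the isopropenyl group, while SN2′ attack at C10 is blocked by the C1 branch.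

**Step 5**
Reactants: 11 3-bromobut-3-en-1-ol
Product: 12 3-bromobut-3-enal
Conditions: Dess–Martin periodinane, NaHCO3, CH2Cl2, 0 °C; used at once as a cold CH2Cl2 solution
Reagents that add atoms: none
Why: Buffered Dess–Martin oxidation is neutral enough to keep the β,γ-unsaturated aldehyde from conjugating.

**Step 6**
Reactants: 10; 12
Product: 15 (1R,3S,3aR,4R,5S,7R,7aS)-3-(2-bromoprop-2-en-1-yl)-1-ethenyl-4-hydroxy-4-methyl-7-(prop-1-en-2-yl)octahydro-2-benzofuran-5-yl octanoate, via oxocarbenium triflate 13 (not isolated), via dioxolan-2-ylium triflate 14 (not isolated)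
Conditions: 12 (1.3 equiv), TMSOTf (1.2 equiv), 2,6-di-tert-butyl-4-methylpyridine, CH2Cl2, −78 to −40 °C; then H2O–THF, NaHCO3, 0 °C to rt
Reagents that add atoms: water, O
Why: Proposed new method: a silyl-Prins cyclisation terminated by the neighbouring allylic ester, in which TMSOTf joins the C2 silyl ether and 12 to the E-oxocarbenium ion 13 (C2–O–C9), the C10=C11 alkene attacks it 5-exo on the face that carries C2 (cis ring fusion, with C3 and C8 both outward and hence 2,9-cis), the developing tertiary C11 cation is captured anti (trans-diaxial) by the carbonyl oxygen of the pseudo-equatorial C12 octanoate to give the cis-fused acyloxonium ion 14, and hydrolysis through the orthoacid frees the tertiary C11–OH while the acyl group stays on the less hindered O12, so that C9, C10 and C11 are set from C1, C2 and C12 and the five-ring closure should outrun seven-ring attack by the isopropenyl group; the closest known reactions are Prins–pinacol tetrahydrofuran syntheses (same cyclisation, different termination) and Winstein/Woodward–Prévost acyloxonium chemistry.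

**Step 7**
Reactants: 15
Product: 16 (1S,3S,3aR,4R,5S,7R,7aS)-1-acetyl-3-(2-bromoprop-2-en-1-yl)-4-hydroxy-4-methyl-7-(prop-1-en-2-yl)octahydro-2-benzofuran-5-yl octanoate
Conditions: Pd(Quinox)Cl2 (5 mol%), AgSbF6 (12 mol%), aq TBHP, CH2Cl2, 0 °C to rt
Reagents that add atoms: tert-butyl hydroperoxide, CC(C)(C)OO
Why: Catalyst-controlled Tsuji–Wacker oxidation converts only the monosubstituted C3=C18 alkene, Markovnikov even next to the ether oxygen, and leaves the 1,1-disubstituted alkene, the vinyl bromide and the C2 stereocentre alone.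

**Step 8**
Reactants: 16; 17 allylmagnesium bromide
Product: 18 (1S,3S,3aR,4R,5S,7R,7aS)-3-(2-bromoprop-2-en-1-yl)-4-hydroxy-1-[(2S)-2-hydroxypent-4-en-2-yl]-4-methyl-7-(prop-1-en-2-yl)octahydro-2-benzofuran-5-yl octanoate
Conditions: MgBr2·OEt2, CH2Cl2, −78 °C; 17 (3 equiv, Et2O), −78 °C; sat. aq NH4Cl
Reagents that add atoms: none
Why: Cram-chelate Grignard addition, in which magnesium ties the ring oxygen to the ketone oxygen and the allyl group enters from the H2 side, away from C1, to give (3S), while the ester is inert at −78 °C.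

**Step 9**
Reactants: 18
Product: 21 (1S,2S,3S,9S,10R,11R,12S,14S,15R)-2,9-epoxycladiell-7(19)-ene-3,11,12,16-tetraol 12-octanoate (seco-oxepane diol), via bis(9-BBN) adduct 19 (not isolated), via macrocyclic C16 borane 20 (not isolated)
Conditions: 9-BBN (4.5 equiv), THF, 0 °C to rt; slow addition to Pd(dppf)Cl2 (15 mol%), AsPh3, Cs2CO3, DMF–THF–H2O, 1 mM, 40 °C; then NaBO3·4H2O, rt
Reagents that add atoms: sodium perborate, [Na+].[Na+].O[B-]1(O)OO[B-](O)(O)OO1
Why: 9-BBN hydroborates the allyl and isopropenyl groups but not the vinyl bromide (C15 becomes R through the usual rotamer with H14 inside and the C1 branch anti to boron, as for other trans-2-substituted isopropenylcyclohexanes), the intramolecular B-alkyl Suzuki–Miyaura coupling joins the unbranched C6–B to C7–Br between the two cis arms of the tetrahydrofuran and forms C7=CH2, and the β-branched C16–B on the opposite face survives to be oxidised with retention.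

**Step 10**
Reactants: 21
Product: 23 target CNP0286133.1, via C16 triflate 22 (not isolated)
Conditions: Tf2O (1.1 equiv), 2,6-lutidine, CH2Cl2, −78 °C to rt; aq NaHCO3
Reagents that add atoms: none
Why: This is the key C–O bond, formed by intramolecular Williamson-type etherification in which only the primary C16–OH is triflated and the tertiary C3–OH displaces it in a 7-exo-tet SN2 closure, with no stereocentre and no alkene touched and the axial C11–OH unable to reach C16.

**Compound list**
1 | (R)-(−)-carvone | CC1=CC[C@H](CC1=O)C(C)=C | starting material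
2 | acrolein | C=CC=O | starting material
3 | lithium α′-dienolate of 1 | CC1=CC[C@H](C=C1O[Li])C(C)=C | intermediate
4 | lithium alkoxide of (5R,6R)-6-[(1R)-1-hydroxyprop-2-en-1-yl]carvone | CC1=CC[C@@H](C(C)=C)[C@H]([C@H](O[Li])C=C)C1=O | intermediate
5 | anti-aldol TES ether (name in step 1) | CC1=CC[C@@H](C(C)=C)[C@H]([C@H](O[Si](CC)(CC)CC)C=C)C1=O | intermediate
6 | epoxy ketone, oxirane trans to isopropenyl (name in step 2) | C[C@@]12O[C@@H]1C[C@@H](C(C)=C)[C@H]([C@H](O[Si](CC)(CC)CC)C=C)C2=O | intermediate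
7 | hydrazone of 6 | C[C@@]12O[C@@H]1C[C@@H](C(C)=C)[C@H]([C@H](O[Si](CC)(CC)CC)C=C)C2=NN | intermediate
8 | transposed allylic alcohol, C12–OH trans to isopropenyl (name in step 3) | CC1=C[C@@H]([C@H](O[Si](CC)(CC)CC)C=C)[C@H](C(C)=C)C[C@H]1O | intermediate
9 | octanoic acid | CCCCCCCC(=O)O | starting material
10 | allylic octanoate, C12–O cis to isopropenyl (name in step 4) | CC1=C[C@@H]([C@H](O[Si](CC)(CC)CC)C=C)[C@H](C(C)=C)C[C@@H]1OC(=O)CCCCCCC | intermediate
11 | 3-bromobut-3-en-1-ol | C=C(Br)CCO | starting material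
12 | 3-bromobut-3-enal | C=C(Br)CC=O | intermediate
13 | C2–O=C9 oxocarbenium triflate | CC1=C[C@@H]([C@H]([O+]=CCC(Br)=C)C=C)[C@H](C(C)=C)C[C@@H]1OC(=O)CCCCCCC.[O-]S(=O)(=O)C(F)(F)F | intermediate
14 | tricyclic 2-heptyl-1,3-dioxolan-2-ylium triflate, cis-fused at C11/C12 | C=C(C)[C@@H]1C[C@@H]3OC(CCCCCCC)=[O+][C@]3(C)[C@@H]2[C@H]1[C@@H](C=C)O[C@H]2CC(Br)=C.[O-]S(=O)(=O)C(F)(F)F | intermediate
15 | cis-fused octahydro-2-benzofuran: C2 vinyl, C9 2-bromoallyl, C11–OH, C12 octanoate (name in step 6) | C=C(C)[C@@H]1C[C@H](OC(=O)CCCCCCC)[C@](C)(O)[C@@H]2[C@H]1[C@@H](C=C)O[C@H]2CC(Br)=C | intermediate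
16 | C3 methyl ketone (name in step 7) | C=C(C)[C@@H]1C[C@H](OC(=O)CCCCCCC)[C@](C)(O)[C@@H]2[C@H]1[C@@H](C(C)=O)O[C@H]2CC(Br)=C | intermediate
17 | allylmagnesium bromide | C=CC[Mg]Br | starting material
18 | (3S) tertiary homoallylic alcohol (name in step 8) | C=C(C)[C@@H]1C[C@H](OC(=O)CCCCCCC)[C@](C)(O)[C@@H]2[C@H]1[C@@H]([C@@](C)(O)CC=C)O[C@H]2CC(Br)=C | intermediate
19 | C6,C16-bis(9-borabicyclo[3.3.1]nonan-9-yl) adduct of 18 | C[C@@H](CB3C4CCCC3CCC4)[C@@H]1C[C@H](OC(=O)CCCCCCC)[C@](C)(O)[C@@H]2[C@H]1[C@@H]([C@@](C)(O)CCCB5C6CCCC5CCC6)O[C@H]2CC(Br)=C | intermediate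
20 | oxonane-closed C16 9-BBN borane | C=C1CCC[C@](C)(O)[C@H]2O[C@@H](C1)[C@H]3[C@@H]2[C@H]([C@@H](C)CB4C5CCCC4CCC5)C[C@H](OC(=O)CCCCCCC)[C@]3(C)O | intermediate
21 | seco-oxepane diol (name in step 9) | C=C1CCC[C@](C)(O)[C@H]2O[C@@H](C1)[C@H]3[C@@H]2[C@H]([C@@H](C)CO)C[C@H](OC(=O)CCCCCCC)[C@]3(C)O | intermediate
22 | C16 trifluoromethanesulfonate of 21 | C=C1CCC[C@](C)(O)[C@H]2O[C@@H](C1)[C@H]3[C@@H]2[C@H]([C@@H](C)COS(=O)(=O)C(F)(F)F)C[C@H](OC(=O)CCCCCCC)[C@]3(C)O | intermediate
23 | CNP0286133.1 | C=C1CCC[C@]2(C)OC[C@H](C)[C@@H]3C[C@H](OC(=O)CCCCCCC)[C@](C)(O)[C@@H]4[C@H]3[C@@H]2O[C@H]4C1 | target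

**Step count**
Total: 10 steps. Longest linear sequence: 9 steps (steps 1–4 and 6–10).

**Three steps most likely to fail**

Step 6 (the new relay). The risks are slow attack by the ester-deactivated C10=C11 alkene, seven-ring Prins closure by the isopropenyl group, and ionisation of the allylic ester.

Step 9 (nine-membered B-alkyl Suzuki closure). The risks are protodeboronation, β-hydride loss and oligomers.
- The fallback sets out from 16 and returns at 23. It closes the oxepane first and the oxonane by carbonyl addition.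
- Chelate-controlled addition of the Grignard reagent from 2-(2-bromoethyl)-1,3-dioxolane to 16 gives the acetal carbinol F1.
- 9-BBN then NaBO3·4H2O gives the primary alcohol F2; only the isopropenyl group can react.
- Tf2O/2,6-lutidine gives the oxepane acetal F3.
- PPTS in wet acetone frees the C6 aldehyde F4.
- Nozaki–Hiyama–Kishi cyclisation (CrCl2, NiCl2 cat., DMSO) gives the nine-membered allylic alcohol F5.
- ClCO2Me/pyridine gives the allylic carbonate F6.
- Tsuji reduction (Pd(OAc)2, PBu3, HCO2NH4) delivers hydride to the more substituted allyl terminus and gives 23 with C7=CH2 intact.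

Step 3 (Wharton reaction on a ketone hindered on both sides).
- The fallback sets out from 6 and returns at 8. It replaces the diazene route by a radical epoxide fragmentation.
- NaBH4/CeCl3·7H2O gives the epoxy alcohol F7; its C10 epimers are irrelevant.
- 1,1′-Thiocarbonyldiimidazole gives the thiocarbonylimidazolide F8.
- Bu3SnH/AIBN (benzene, 80 °C) generates the C10 radical, which opens the oxirane to C10=C11. The resulting C12 alkoxy radical is reduced to 8 with the C12–O bond unchanged.

**Further compounds**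
F1 | step 9 | (3S) carbinol carrying a 2-(1,3-dioxolan-2-yl)ethyl arm | C=C(C)[C@@H]1C[C@H](OC(=O)CCCCCCC)[C@](C)(O)[C@@H]2[C@H]1[C@@H]([C@@](C)(O)CCC3OCCO3)O[C@H]2CC(Br)=C
F2 | step 9 | (15R) C16 primary alcohol of F1 | C[C@@H](CO)[C@@H]1C[C@H](OC(=O)CCCCCCC)[C@](C)(O)[C@@H]2[C@H]1[C@@H]([C@@](C)(O)CCC3OCCO3)O[C@H]2CC(Br)=C
F3 | step 9 | tricyclic oxepane acetal | O1CCOC1CC[C@]2(C)OC[C@H](C)[C@@H]3C[C@H](OC(=O)CCCCCCC)[C@](C)(O)[C@@H]4[C@H]3[C@@H]2O[C@H]4CC(Br)=C
F4 | step 9 | tricyclic oxepane C6 aldehyde | O=CCC[C@]2(C)OC[C@H](C)[C@@H]3C[C@H](OC(=O)CCCCCCC)[C@](C)(O)[C@@H]4[C@H]3[C@@H]2O[C@H]4CC(Br)=C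
F5 | step 9 | 6-hydroxy derivative of 23 (C6 configuration open) | C=C1C(O)CC[C@]2(C)OC[C@H](C)[C@@H]3C[C@H](OC(=O)CCCCCCC)[C@](C)(O)[C@@H]4[C@H]3[C@@H]2O[C@H]4C1
F6 | step 9 | C6 methyl carbonate of F5 | C=C1C(OC(=O)OC)CC[C@]2(C)OC[C@H](C)[C@@H]3C[C@H](OC(=O)CCCCCCC)[C@](C)(O)[C@@H]4[C@H]3[C@@H]2O[C@H]4C1
F7 | step 3 | epoxy alcohol from 6 (C10 epimers) | C[C@@]12O[C@@H]1C[C@@H](C(C)=C)[C@H]([C@H](O[Si](CC)(CC)CC)C=C)C2O
F8 | step 3 | O-(imidazol-1-ylthiocarbonyl) derivative of F7 | C[C@@]12O[C@@H]1C[C@@H](C(C)=C)[C@H]([C@H](O[Si](CC)(CC)CC)C=C)C2OC(=S)n3ccnc3
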